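- Start from a ratio, x, starting material over partner as charged: it is 0.500 in this flask. Starting material is the limiting reagent in this flask, with 10 mM against 20.0 mM of partner, so I write its balance in fractions of its charge: what is left, target with its crystals, isomer, side product and homo dimer add up to the whole charge.

| setting | ash | birch | larch | flask |
|---|---|---|---|---|
| starting material | 10 mM | 10 mM | 20 mM | 10 mM |
| partner | 10 mM | 40 mM | 20 mM | 20.0 mM |
| remark | run made earlier | run made earlier | run made earlier |  |
| time |  |  |  | 6.0 h |

- ash (time / h: isomer of the product / %, target / %): 0.500: 5, 24; 0.833: 7, 27; 1.33: 9, 27; 2.00: 11, 29; 3.00: 15, 25; 5.00: 18, 19; 8.00: 22, 6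
- birch (time / h: isomer of the product / %, target / %): 1.00: 16, 63; 2.00: 21, 62; 3.00: 24, 60; 4.00: 21, 62; 5.00: 23, 57; 6.00: 26, 54; 8.00: 29, 51
- larch (time / h: isomer of the product / %, target / %): 0.667: 9, 34; 2.00: 10, 37; 3.00: 11, 42; 5.00: 16, 36; 8.00: 17, 34

(each reading ± 1.5 percentage points)

- a species is counted by the starting material in it: one homo dimer or side product counts as two
- amounts and yields of target count crystals too
- given per volume of solution although it is solid: crystals
- candidate steps: starting material + partner <-> isomer of the product; 2 starting material -> homo dimer; starting material + target -> side product; starting material + partner <-> target; crystals <-> target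

- ratio of isomer of the product to target at 25 s
- ratio of isomer of the product to target at 12 min
- ratio of isomer of the product to target at 6.0 h
- which of isomer of the product and target there is more of at 6.0 h

- First instants: the couplings race. You read isomer/target at 0.208 in ash, 0.254 in birch and 0.265 in larch, so target forms faster. These first readings come no earlier than 0.500 h, and the ash ratio rises to 0.259 at 0.833 h, so I expect a lower ratio at 25 s.
- Middle: in birch, target stalls. Birch reads 63% at 1.00 h and 60% at 3.00 h, while isomer climbs from 16% to 24%.
- End: in ash, target falls from 29% at 2.00 h to 6% at 8.00 h. I carry one quantity from here, the outside share, the fraction of the charge in neither target nor isomer: the fraction held by starting material left, homo dimer and side product.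
- At 5.00 h the readings give an outside share of 63.0% in ash, 48.0% in larch and 20.0% in birch, so it is larger in ash and larch than in birch, which has the lower x. My straight line in x, through birch and the mean of ash and larch, gives 31.8% for this flask, and I carry that estimate on to 6.0 h.
- For this flask I take isomer from the birch reading at 6.00 h, 26%, which is less than an even split of the fraction inside target and isomer. So I put target ahead in this flask, with a ratio of 0.616 at 6.0 h.
- The forecast gives ratios of 0.14 at 25 s, 0.17 at 12 min and 0.65 at 6.0 h, with target ahead: “Target should still lead, though uncertainty remains over whether crystals form.”
- The flask gives ratios of 0.0822 at 25 s, 0.203 at 12 min and 0.591 at 6.0 h, with target ahead.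

    starting material + partner ⇌ isomer of the product (K = 840 /M, k = 26.0 /M/h)
    2 starting material → homo dimer (k = 66.0 /M/h)
    starting material + target → side product (k = 79.0 /M/h)
    starting material + partner ⇌ target (K = 17.0 /M, k = 340 /M/h)
    crystals ⇌ target, rate k5*(cs5 - [target]) while solid is left; crystals form when [target] > cs5 (solubility = 0.190 mM, k = 9.40 /h)

- At 6.0 h this flask holds target 40.1%, of which 38.4% is crystals, and isomer 23.7%, so its outside share is 36.3% against my 31.8%. Now take the neighbouring flask with 17 mM of starting material, where x is 0.850. The same line gives an outside share of 48.4%. That neighbour's outside share comes to 46.2%, with target 37.1%, isomer 16.7% and a ratio of 0.452.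

All runs were generated by integration for an exercise; the scatter is artificial.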